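## Analysis of the target

CNP0164901.1 (35) is a halimane-type diterpenoid acid. In halimane numbering, ring A (C1–C5, C10) is a cyclohexene with a trisubstituted C1=C10 olefin, ring B (C5–C10) is saturated, and C9 carries the chain C11–C15. The core has four stereocentres: quaternary C4 (methyl C19, carboxyl C18), C5 (H), C8 (methyl C17) and quaternary C9 (methyl C20, chain). The chain adds C13 (tertiary carbinol with methyl C16) and C14 (acetoxy) next to the primary C15 hydroxyl; the configuration is 4S,5S,8R,9S,13S,14R. H5, the carboxyl C18 and the C11 chain lie on one face of the bicycle, and the three methyls C17, C19 and C20 on the other. The C13/C14 pair corresponds to anti addition of two oxygens to an (E)-C13=C14 olefin. The sensitive points are the secondary acetate between a free primary and a free tertiary hydroxyl (base-labile, prone to acyl migration), the hindered free acid, and the C1=C10 olefin, which must neither move to C5=C10 nor be reduced. The difficulty is the adjacent quaternary C9 and tertiary C8 in a ring B without any functional group, in a fixed relation to C5 and the remote quaternary C4. The route rests on one feature: C8 and C9 both lie in ring B and C9 carries C11, so C11 can start as a carboxyl carbon tied through oxygen to C6, giving a six-membered lactone (C9, C11, O, C6, C5, C10) from which C6 can pass a three-carbon unit (C7, C8, C17) to C9.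

## Retrosynthetic reasoning

35 ⇒ 32. The C14 acetyl C–O bond is cut last, through 34 and 33. The 14-acetate beside a free 15-hydroxyl is the one arrangement that cannot survive base, so it has to follow every basic step. The forward steps must tell the secondary hydroxyl from the primary and the tertiary one: the primary hydroxyl and the acid are silylated (33), the secondary hydroxyl is acetylated (34), and both silyl groups come off under mildly acidic conditions.

32 ⇒ 29. The C13–O and C14–O bonds are traced through epoxy alcohol 30 to the (E)-allylic alcohol 29. The two centres are far from the core, so only reagent control can set them, and the anti relation of the two oxygens calls for epoxidation followed by one inversion. Opening 30 under basic conditions inverts C14 and leaves C13 untouched. The same basic medium cleaves the hindered C18 methyl ester (through 31), so the acid appears without a separate step.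

29 ⇒ 23. The chain is cut at C13=C14 (28 from ketone 26 and phosphonate 27) and at C11=C12 (enone 25 from aldehyde 23 and phosphonate 24). C11 is neopentyl, so it can be extended only through its carbonyl, not by substitution. Hydrogenation of 25 to 26 then removes the C11=C12 olefin and the ring B olefin C6=C7 in one operation, and has to leave the hindered C1=C10 olefin alone.

23 ⇒ 21. Only the oxidation level of C11 changes. The forward step must reduce the C11 acid in the presence of the C18 methyl ester and two olefins, which excludes hydroboration-prone reagents and is done through acid chloride 22.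

21 ⇒ 18 (key disconnection). The C8–C9 bond is cut and C11 is reconnected through oxygen to C6, which gives lactone 18 with a (Z)-propenyl group on C6. This is the one place where C8 and C9 can be made together from a single existing centre. In the silyl ketene acetal 19 the enolate geometry is fixed by the ring, the [3,3] shift can only pass through a boat, C6 decides the face of C9, and the olefin geometry decides C8. The C6 oxygen ends as part of the C11 carboxyl and leaves no trace in ring B.

18 ⇒ 13. The lactone C–O bond is opened to hydroxy diester 17, the (Z)-olefin is taken back to the alkyne of 16, and the C9–C10 bond is cut to alkenyl iodide 13 and zinc reagent 15 (from 14). Cutting at C9–C10 lets the acidic C9–H enter only after all strongly basic steps, and the iodide places the C1=C10 olefin without ambiguity.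

13 ⇒ 10. The C6 carbinol is taken back to ynone 12, so that C6 is set by a reagent and not by the substrate, and 12 to the epimeric alcohols 11. The C5–C6 bond of 11 is cut to the but-2-ynyl ether 10, the substrate of a [2,3]-Wittig shift. The cut is placed there because C5 sits next to the quaternary C4, whose two substituents are too alike to direct an intermolecular addition. In the sigmatropic shift the new bond must form on the face that carried the C1 oxygen; the same step moves the olefin to C1=C10 and removes the C1 oxygen.

10 ⇒ 6. Ether 10 comes from allylic alcohol 8 and bromide 9. The C1 carbinol of 8 is set by reagent-controlled reduction of iodoenone 7, which comes from enone 6 by α-iodination. The iodine serves three times: as the large group in the reduction, as a spectator in the [2,3] shift, and as the handle for C9.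

6 ⇒ 1 + 2. Ring A is cut at C1–C2 and C3–C4 into diene 1 and enal 2. The cycloadduct 3 gives keto aldehyde 4 on acidic work-up, and oxidation and esterification (5, 6) bring C18 to its final oxidation level. This sets the quaternary C4 in the first step, from which C1, C5, C6, C9 and C8 are derived in turn.

## Alternatives that were turned down

Alternative 1: Both rings are cut at once, at C4–C5 and C9–C10, back to an open-chain epoxy diene. In the forward step an aluminium Lewis acid opens the epoxide and the two olefins close rings A and B. The bicyclic cation is then expected to relax by a hydride shift from C9, a methyl shift from C10 to C9 and loss of a proton from C1, giving the 3-hydroxy-18-silyloxy halim-1(10)-ene sulfone A1.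
- For it: one operation builds two rings, C4, C5, C8 and C9 from a precursor whose only stereocentres come from one asymmetric epoxidation. In step economy for the core it is clearly stronger than the chosen route.
- Against it: nothing in the flask tells the cation to stop after exactly two shifts (no shift gives a labdane, further shifts a clerodane), or to lose H1 and not H5. The C8 configuration depends on the folding of the chain. A1 still needs removal of the C3 hydroxyl, oxidation of C18 from silyl ether to acid, and a sulfone alkylation that has to bring in C13 and C14.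
- Comparison: the chosen route is longer, but each centre is tied to one controlling element (catalyst, reagent or pericyclic geometry) and the olefin is placed by construction, not by the fate of a cation.

Alternative 2: Only the C4–C5 bond of ring A is cut, with ring B and its C8/C9 centres already present. In the forward step anodic oxidation of a ketene dithioacetal at C4/C18 gives a radical cation. C5 of an allylsilane attacks it, silicon leaves C1, and the olefin ends at C1=C10, giving A2 with C18 as a 2-methoxy-1,3-dithiane.
- For it: ring A, the quaternary C4, C5 and the regiodefined olefin come in one step, and C18 arrives at the acid oxidation level. Silicon fixes the olefin position as securely as the sigmatropic transposition of the chosen route, and the cyclisation is shorter than steps 4 to 7 here.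
- Against it: the C4/C5 relation depends on how a flexible chain folds onto a fully substituted radical-cation carbon. The hardest element of the target, the C8/C9 pair and its relation to C5, is not solved but moved into the synthesis of the ring B precursor.
- Comparison: the chosen route spends its key step on exactly that pair and derives C5 by chirality transfer from a reagent-set carbinol.

Alternative 3: Ring A is cut at C2–C3 and C4–C5, a Diels–Alder reaction on a ring B diene (C2=C1–C10=C5). The doubly activated methylene dienophile is held as an ester on the C6 oxygen. The tether forces the carbonyl that becomes C19 to be cis to the C6 oxygen and leaves the methyl ester as C18, giving the tricyclic lactone A3.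
- For it: C4 and C5 are set in a single intramolecular step with the olefin in place, and the dienophile is very reactive. On this point it is stronger than the chosen route, which needs a cycloaddition, a reduction and a [2,3] shift for the same two centres.
- Against it: C4 then carries two carboxyl-level carbons. C19 must be taken down from lactone to methyl and the C6 oxygen removed, two deoxygenations next to the C18 ester. The ring B diene with C8 and C9 already set has to be made first.
- Comparison: in the chosen route the C6 oxygen is not a burden to be removed. It is the tether and the leaving group of the key step and ends as the C11 carboxyl.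

Key step: step 13

Remarks on assumptions: (a) the sense of induction of the chiral diol in step 1 is assumed to give (S)-4; if it does not, the antipodal diol is used. (b) 11 is carried as a mixture of C6 epimers and 16 and 17 as mixtures of C9 epimers; these centres are erased in steps 8 and 13. 18 is drawn as one C9 epimer and is used together with the other.

## Steps

Step 1
Reactants: 1 (E)-1-(dimethylamino)-3-(tert-butyldimethylsilyloxy)buta-1,3-diene; 2 methacrolein
Product: 4 (S)-1-methyl-4-oxocyclohex-2-ene-1-carbaldehyde, via cycloadduct 3 (not isolated)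
Conditions: (R,R)-1-naphthyl-TADDOL (20 mol %), toluene, −78 °C; then 1 M aq. HCl, THF, 0 °C
Reagents that add atoms: none
Why: Diels–Alder reaction of the electron-rich aminosilyloxy diene with the enal, which is activated and shielded on one face by hydrogen bonding to the chiral diol; the endo adduct 3 should lose the silyl group and dimethylamine on acidic work-up to give the enone. The quaternary C4 is set here by the catalyst.

Step 2
Reactants: 4 (S)-1-methyl-4-oxocyclohex-2-ene-1-carbaldehyde
Product: 5 (S)-1-methyl-4-oxocyclohex-2-ene-1-carboxylic acid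
Conditions: NaClO2, NaH2PO4, 2-methylbut-2-ene, t-BuOH/H2O, 0 → 25 °C
Reagents that add atoms: sodium chlorite, [Na+].[O-]Cl=O
Why: Pinnick oxidation; chlorous acid oxidises only the aldehyde, and the scavenger should keep hypochlorite away from the enone. C4 has no hydrogen and cannot epimerise.

Step 3
Reactants: 5 (S)-1-methyl-4-oxocyclohex-2-ene-1-carboxylic acid
Product: 6 methyl (S)-1-methyl-4-oxocyclohex-2-ene-1-carboxylate
Conditions: MeI, K2CO3, DMF, 25 °C
Reagents that add atoms: iodomethane, CI
Why: O-alkylation of the carboxylate (SN2 on iodomethane), which avoids acyl substitution at the hindered carboxyl; the carbonate is too weak to enolise the enone.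

Step 4
Reactants: 6 methyl (S)-1-methyl-4-oxocyclohex-2-ene-1-carboxylate
Product: 7 methyl (S)-3-iodo-1-methyl-4-oxocyclohex-2-ene-1-carboxylate
Conditions: I2, pyridine, CH2Cl2, 25 °C
Reagents that add atoms: iodine, II
Why: α-Iodination of the enone by pyridine addition, iodination of the enolate and elimination; 4,4-disubstituted cyclohexenones are known to react. The iodine on C10 is the large group for step 5 and the handle for step 10.

Step 5
Reactants: 7 methyl (S)-3-iodo-1-methyl-4-oxocyclohex-2-ene-1-carboxylate
Product: 8 methyl (1S,4S)-4-hydroxy-3-iodo-1-methylcyclohex-2-ene-1-carboxylate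
Conditions: (R)-2-methyl-CBS-oxazaborolidine (0.2 equiv), BH3·SMe2, THF, −30 °C; MeOH quench
Reagents that add atoms: none
Why: Corey–Bakshi–Shibata reduction; the iodovinyl arm acts as the large group, so the (R)-catalyst should give the (S)-carbinol, whose oxygen on C1 is cis to methyl C19. The centre is reagent-controlled because C4 is remote; the minor enantiomer of 7 would give a separable diastereomer, which should raise the enantiomeric purity.

Step 6
Reactants: 8 methyl (1S,4S)-4-hydroxy-3-iodo-1-methylcyclohex-2-ene-1-carboxylate; 9 1-bromobut-2-yne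
Product: 10 methyl (1S,4S)-4-(but-2-yn-1-yloxy)-3-iodo-1-methylcyclohex-2-ene-1-carboxylate
Conditions: NaH, THF/DMF, 0 °C; then 9, Bu4NI (cat.), 0 → 25 °C
Reagents that add atoms: none
Why: Williamson etherification of the allylic alkoxide with a reactive propargylic bromide. The alkoxide is trans to the C18 ester across the ring and cannot lactonise.

Step 7
Reactants: 10 methyl (1S,4S)-4-(but-2-yn-1-yloxy)-3-iodo-1-methylcyclohex-2-ene-1-carboxylate
Product: 11 methyl (1S,2S)-2-(1-hydroxybut-2-yn-1-yl)-3-iodo-1-methylcyclohex-3-ene-1-carboxylate (both carbinol epimers)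
Conditions: LiN(i-Pr)2 (2.5 equiv), THF, −78 → −30 °C; aq. NH4Cl
Reagents that add atoms: none
Why: [2,3]-Wittig rearrangement: the amide base removes a propargylic α-oxy proton, and the carbanion bonds to C5 through a five-membered suprafacial transition state, so C6 arrives on the face that carried the C1 oxygen (cis to C19), the olefin moves to C1=C10 and the oxygen leaves C1. An amide base is used so that neither iodine–lithium exchange nor addition to the ester occurs. The C6 configuration is not relied on, since it is erased in step 8.

Step 8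
Reactants: 11 methyl (1S,2S)-2-(1-hydroxybut-2-yn-1-yl)-3-iodo-1-methylcyclohex-3-ene-1-carboxylate (both carbinol epimers)
Product: 12 methyl (1S,2S)-2-(but-2-ynoyl)-3-iodo-1-methylcyclohex-3-ene-1-carboxylate
Conditions: Dess–Martin periodinane, NaHCO3, CH2Cl2, 0 → 25 °C
Reagents that add atoms: none
Why: Dess–Martin oxidation of the propargylic alcohol under buffered, non-basic conditions, chosen so that the now acidic H5 (α to the ynone and allylic) is not removed. Both epimers of 11 converge on one ynone.

Step 9
Reactants: 12 methyl (1S,2S)-2-(but-2-ynoyl)-3-iodo-1-methylcyclohex-3-ene-1-carboxylate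
Product: 13 methyl (1S,2S)-2-[(1S)-1-hydroxybut-2-yn-1-yl]-3-iodo-1-methylcyclohex-3-ene-1-carboxylate
Conditions: Ru[(S,S)-TsNCHPhCHPhNH](p-cymene) (3 mol %), i-PrOH, 25 °C
Reagents that add atoms: none
Why: Noyori-type asymmetric transfer hydrogenation of an alkynyl ketone; hydride and proton are delivered in a six-membered transition state in which the alkynyl group takes the place of the π-substituent, so the (S,S)-complex is expected to give the (6S)-carbinol. The catalyst has to override the Felkin–Anh preference of the substrate. The base-free amido complex is chosen to keep C5 from epimerising.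

Step 10
Reactants: 13 methyl (1S,2S)-2-[(1S)-1-hydroxybut-2-yn-1-yl]-3-iodo-1-methylcyclohex-3-ene-1-carboxylate; 14 methyl 2-bromopropanoate
Product: 16 methyl (1S,2S)-2-[(1S)-1-hydroxybut-2-yn-1-yl]-3-(1-methoxy-1-oxopropan-2-yl)-1-methylcyclohex-3-ene-1-carboxylate (C9 epimers), via zinc reagent 15 (not isolated)
Conditions: 14, Zn dust, Me3SiCl (cat.), THF, 25 °C (forms 15); then 13, Pd[P(t-Bu)3]2 (5 mol %), THF, 25 → 45 °C
Reagents that add atoms: none
Why: Negishi coupling of a Reformatsky reagent with an alkenyl iodide (oxidative addition at C10, transmetalation of the zinc ester enolate, reductive elimination); the olefin stays at C1=C10 and C9 enters as a mixture of epimers, which does not matter. An excess of 15 covers any protonolysis by the free hydroxyl, and kinetic α-protonation on work-up should keep the ester unconjugated.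

Step 11
Reactants: 16 methyl (1S,2S)-2-[(1S)-1-hydroxybut-2-yn-1-yl]-3-(1-methoxy-1-oxopropan-2-yl)-1-methylcyclohex-3-ene-1-carboxylate (C9 epimers)
Product: 17 methyl (1S,2S)-2-[(1R,2Z)-1-hydroxybut-2-en-1-yl]-3-(1-methoxy-1-oxopropan-2-yl)-1-methylcyclohex-3-ene-1-carboxylate (C9 epimers)
Conditions: H2 (1 atm), Pd/CaCO3 poisoned with Pb(OAc)2, quinoline, EtOAc, 25 °C
Reagents that add atoms: none
Why: Lindlar semihydrogenation; syn addition of hydrogen to the internal alkyne gives the (Z)-olefin, and the hindered trisubstituted C1=C10 olefin should not react. It is done before lactonisation so that no allylic or propargylic carboxylate is exposed to palladium; the C6 descriptor changes from S to R only because the priorities change.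

Step 12
Reactants: 17 methyl (1S,2S)-2-[(1R,2Z)-1-hydroxybut-2-en-1-yl]-3-(1-methoxy-1-oxopropan-2-yl)-1-methylcyclohex-3-ene-1-carboxylate (C9 epimers)
Product: 18 methyl (1R,4R,8S,8aS)-4,8-dimethyl-3-oxo-1-[(Z)-prop-1-en-1-yl]-3,4,6,7,8,8a-hexahydro-1H-isochromene-8-carboxylate (with its 4S epimer)
Conditions: pyridinium p-toluenesulfonate (0.2 equiv), toluene, 80 °C, 5 Å molecular sieves
Reagents that add atoms: none
Why: Acid-catalysed lactonisation of a δ-hydroxy ester, driven by removal of methanol; the unhindered C11 ester should close the six-membered ring, while the tertiary C18 ester is hindered and trans to C6. The weak acid is chosen to avoid ionising the allylic alcohol and moving the β,γ-olefin into conjugation.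

Step 13
Reactants: 18 methyl (1R,4R,8S,8aS)-4,8-dimethyl-3-oxo-1-[(Z)-prop-1-en-1-yl]-3,4,6,7,8,8a-hexahydro-1H-isochromene-8-carboxylate (with its 4S epimer)
Product: 21 (1S,2R,4aS,5S)-5-(methoxycarbonyl)-1,2,5-trimethyl-1,2,4a,5,6,7-hexahydronaphthalene-1-carboxylic acid, via silyl ketene acetal 19 (not isolated), via trimethylsilyl ester 20 (not isolated)
Conditions: LiN(i-Pr)2, Me3SiCl/Et3N, THF, −78 °C; then toluene, 25 → 100 °C; 1 M aq. HCl, THF, 25 °C
Reagents that add atoms: none
Why: LiN(i-Pr)2 removes H9 (α to the lactone carbonyl and allylic to C1=C10) and Me3SiCl traps the dienolate on oxygen as 19, whose C9=C11 geometry is fixed by the ring, so both C9 epimers converge. On warming, 19 should undergo an Ireland–Claisen [3,3] shift in which C8 bonds to C9 as the C6–O bond breaks; the lactone contracts to carbocyclic ring B with a C6=C7 olefin, and C11 is released as silyl ester 20, which the acidic work-up hydrolyses to 21. The closest known reaction type is the Ireland–Claisen ring contraction of 6-alkenyl δ-lactone silyl ketene acetals to cyclohexene carboxylic acids, which runs through the same boat. Ring B is closed by suprafacial bond formation across the 1,4-positions of the lactone in a boat-like, bicyclo[2.2.2]-type transition state, the only geometry in which the propenyl terminus reaches C9. C9 is controlled by C6: C8 can add only to the face of the ketene acetal that carries the axial propenyl group, which is the face cis to the C5–C4 bond, so C11 ends cis to H5 and C20 trans to it. C8 is controlled by the olefin geometry: in the forced boat the (Z)-methyl points toward the C5–C10 bridge and so becomes cis to C20 and trans to C11. The step needs α-bonding of the dienolate and O-silylation; C1 cannot reach C8, and the α-methyl group with the chlorosilane/amine quench should favour O-silylation. The (Z)-methyl is eclipsed with C10 in the boat, which is the main strain and the reason heating is expected to be needed.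

Step 14
Reactants: 21 (1S,2R,4aS,5S)-5-(methoxycarbonyl)-1,2,5-trimethyl-1,2,4a,5,6,7-hexahydronaphthalene-1-carboxylic acid
Product: 23 methyl (1S,5S,6R,8aS)-5-formyl-1,5,6-trimethyl-1,2,3,5,6,8a-hexahydronaphthalene-1-carboxylate, via acid chloride 22 (not isolated)
Conditions: (COCl)2, DMF (cat.), CH2Cl2, 0 → 25 °C; then LiAlH(O-t-Bu)3, THF, −78 °C
Reagents that add atoms: none
Why: The acid is activated as its chloride, and the hindered alkoxyaluminium hydride reduces an acid chloride to the aldehyde and stops there. Neither reagent touches the C18 methyl ester or the two olefins, which borane would not spare; C9 has no hydrogen, so no ketene or epimer can form.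

Step 15
Reactants: 23 methyl (1S,5S,6R,8aS)-5-formyl-1,5,6-trimethyl-1,2,3,5,6,8a-hexahydronaphthalene-1-carboxylate; 24 dimethyl (2-oxopropyl)phosphonate
Product: 25 methyl (1S,5S,6R,8aS)-1,5,6-trimethyl-5-[(E)-3-oxobut-1-en-1-yl]-1,2,3,5,6,8a-hexahydronaphthalene-1-carboxylate
Conditions: 24, NaH, THF, 0 °C; then 23, 0 → 40 °C
Reagents that add atoms: none
Why: Horner–Wadsworth–Emmons olefination of a non-enolisable neopentyl aldehyde with a stabilised phosphonate anion; the (E)-enone is expected, and its geometry is lost in the next step anyway.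

Step 16
Reactants: 25 methyl (1S,5S,6R,8aS)-1,5,6-trimethyl-5-[(E)-3-oxobut-1-en-1-yl]-1,2,3,5,6,8a-hexahydronaphthalene-1-carboxylate
Product: 26 methyl (1S,5S,6R,8aS)-1,5,6-trimethyl-5-(3-oxobutyl)-1,2,3,5,6,7,8,8a-octahydronaphthalene-1-carboxylate
Conditions: H2 (4 atm), RhCl(PPh3)3 (10 mol %), benzene/EtOH, 25 °C
Reagents that add atoms: none
Why: Homogeneous hydrogenation with RhCl(PPh3)3 reduces disubstituted olefins (the enone C11=C12 and the ring olefin C6=C7) but not the trisubstituted C1=C10 olefin flanked by the quaternary C9, and it does not isomerise olefins. No stereocentre is formed.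

Step 17
Reactants: 26 methyl (1S,5S,6R,8aS)-1,5,6-trimethyl-5-(3-oxobutyl)-1,2,3,5,6,7,8,8a-octahydronaphthalene-1-carboxylate; 27 triethyl phosphonoacetate
Product: 28 methyl (1S,5S,6R,8aS)-5-[(E)-5-ethoxy-3-methyl-5-oxopent-3-en-1-yl]-1,5,6-trimethyl-1,2,3,5,6,7,8,8a-octahydronaphthalene-1-carboxylate
Conditions: 27, NaH, THF, 0 °C; then 26, 25 → 65 °C
Reagents that add atoms: none
Why: Horner–Wadsworth–Emmons olefination of a methyl ketone; the ester should end mainly trans to the longer chain, giving the (E)-enoate, and the minor (Z)-isomer would be removed by chromatography here or after step 18.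

Step 18
Reactants: 28 methyl (1S,5S,6R,8aS)-5-[(E)-5-ethoxy-3-methyl-5-oxopent-3-en-1-yl]-1,5,6-trimethyl-1,2,3,5,6,7,8,8a-octahydronaphthalene-1-carboxylate
Product: 29 methyl (1S,5S,6R,8aS)-5-[(E)-5-hydroxy-3-methylpent-3-en-1-yl]-1,5,6-trimethyl-1,2,3,5,6,7,8,8a-octahydronaphthalene-1-carboxylate
Conditions: i-Bu2AlH (2.2 equiv), CH2Cl2, −78 °C; aq. potassium sodium tartrate
Reagents that add atoms: none
Why: 1,2-Reduction of the unhindered conjugated ester to the allylic alcohol; at low temperature the tertiary, neopentyl C18 methyl ester should react much more slowly and survive.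

Step 19
Reactants: 29 methyl (1S,5S,6R,8aS)-5-[(E)-5-hydroxy-3-methylpent-3-en-1-yl]-1,5,6-trimethyl-1,2,3,5,6,7,8,8a-octahydronaphthalene-1-carboxylate
Product: 30 methyl (1S,5S,6R,8aS)-5-{2-[(2S,3S)-3-(hydroxymethyl)-2-methyloxiran-2-yl]ethyl}-1,5,6-trimethyl-1,2,3,5,6,7,8,8a-octahydronaphthalene-1-carboxylate
Conditions: Ti(O-i-Pr)4 (10 mol %), L-(+)-diethyl tartrate (12 mol %), t-BuOOH, 4 Å molecular sieves, CH2Cl2, −20 °C
Reagents that add atoms: tert-butyl hydroperoxide, CC(C)(C)OO
Why: Sharpless asymmetric epoxidation of a trisubstituted (E)-allylic alcohol; with the L-(+)-tartrate the oxygen should be delivered to the face that gives the (13S,14S)-epoxide, as with other (E)-3-methylalk-2-en-1-ols. The centres are reagent-controlled, and the C1=C10 olefin, which is not allylic to a hydroxyl, is not epoxidised.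

Step 20
Reactants: 30 methyl (1S,5S,6R,8aS)-5-{2-[(2S,3S)-3-(hydroxymethyl)-2-methyloxiran-2-yl]ethyl}-1,5,6-trimethyl-1,2,3,5,6,7,8,8a-octahydronaphthalene-1-carboxylate
Product: 32 (1S,5S,6R,8aS)-1,5,6-trimethyl-5-[(3S,4R)-3,4,5-trihydroxy-3-methylpentyl]-1,2,3,5,6,7,8,8a-octahydronaphthalene-1-carboxylic acid, via triol methyl ester 31 (not isolated)
Conditions: KOH, DMSO/H2O (3:1), 90 °C; then 1 M aq. HCl to pH 3
Reagents that add atoms: potassium hydroxide, [K+].[OH-]
Why: Payne rearrangement (the C15 alkoxide attacks C14 with inversion) followed by hydroxide opening of the terminal epoxide at C15; C13 keeps its oxygen, so the (13S,14S)-epoxide should give the (13S,14R)-triol, and direct attack of hydroxide at C14 would give the same isomer. The same hot hydroxide then saponifies the hindered C18 ester, so the acid is freed before the base-labile acetate exists.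

Step 21
Reactants: 32 (1S,5S,6R,8aS)-1,5,6-trimethyl-5-[(3S,4R)-3,4,5-trihydroxy-3-methylpentyl]-1,2,3,5,6,7,8,8a-octahydronaphthalene-1-carboxylic acid
Product: 33 tert-butyldimethylsilyl (1S,5S,6R,8aS)-5-[(3S,4R)-5-(tert-butyldimethylsilyloxy)-3,4-dihydroxy-3-methylpentyl]-1,5,6-trimethyl-1,2,3,5,6,7,8,8a-octahydronaphthalene-1-carboxylate
Conditions: t-BuMe2SiCl (2.3 equiv), imidazole, DMF, 0 °C
Reagents that add atoms: tert-butyldimethylsilyl chloride, CC(C)(C)[Si](C)(C)Cl
Why: Silylation of the carboxyl and of the primary hydroxyl; the secondary hydroxyl next to a fully substituted carbon and the tertiary hydroxyl should not react at 0 °C. The silyl ester is used without chromatography and keeps the acid from forming a mixed anhydride in step 22.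

Step 22
Reactants: 33 tert-butyldimethylsilyl (1S,5S,6R,8aS)-5-[(3S,4R)-5-(tert-butyldimethylsilyloxy)-3,4-dihydroxy-3-methylpentyl]-1,5,6-trimethyl-1,2,3,5,6,7,8,8a-octahydronaphthalene-1-carboxylate
Product: 34 tert-butyldimethylsilyl (1S,5S,6R,8aS)-5-[(3S,4R)-4-acetoxy-5-(tert-butyldimethylsilyloxy)-3-hydroxy-3-methylpentyl]-1,5,6-trimethyl-1,2,3,5,6,7,8,8a-octahydronaphthalene-1-carboxylate
Conditions: Ac2O, 4-(dimethylamino)pyridine (cat.), pyridine, CH2Cl2, 0 → 25 °C
Reagents that add atoms: acetic anhydride, CC(=O)OC(C)=O
Why: Nucleophile-catalysed acylation of the only free secondary hydroxyl; the tertiary C13 hydroxyl should be far slower under these conditions.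

Step 23
Reactants: 34 tert-butyldimethylsilyl (1S,5S,6R,8aS)-5-[(3S,4R)-4-acetoxy-5-(tert-butyldimethylsilyloxy)-3-hydroxy-3-methylpentyl]-1,5,6-trimethyl-1,2,3,5,6,7,8,8a-octahydronaphthalene-1-carboxylate
Product: 35 (1S,5S,6R,8aS)-5-[(3S,4R)-4-acetoxy-3,5-dihydroxy-3-methylpentyl]-1,5,6-trimethyl-1,2,3,5,6,7,8,8a-octahydronaphthalene-1-carboxylic acid (CNP0164901.1)
Conditions: HF·pyridine, pyridine/THF, 0 → 25 °C; aqueous work-up at pH 5
Reagents that add atoms: none
Why: Fluoride cleaves the silyl ether and the silyl ester in one operation. The buffered, mildly acidic medium is chosen because acetyl migration from O14 to O15 is base-catalysed.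

## Compound list

1 | (E)-1-(dimethylamino)-3-(tert-butyldimethylsilyloxy)buta-1,3-diene | CN(C)/C=C/C(=C)O[Si](C)(C)C(C)(C)C | starting material
2 | methacrolein | CC(=C)C=O | starting material
3 | (1S,2R)-4-(tert-butyldimethylsilyloxy)-2-(dimethylamino)-1-methylcyclohex-3-ene-1-carbaldehyde (endo cycloadduct) | O=C[C@@]1(C)CCC(O[Si](C)(C)C(C)(C)C)=C[C@H]1N(C)C | intermediate
4 | (S)-1-methyl-4-oxocyclohex-2-ene-1-carbaldehyde | O=C[C@]1(C)C=CC(=O)CC1 | intermediate
5 | (S)-1-methyl-4-oxocyclohex-2-ene-1-carboxylic acid | OC(=O)[C@]1(C)C=CC(=O)CC1 | intermediate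
6 | methyl (S)-1-methyl-4-oxocyclohex-2-ene-1-carboxylate | COC(=O)[C@]1(C)C=CC(=O)CC1 | intermediate
7 | methyl (S)-3-iodo-1-methyl-4-oxocyclohex-2-ene-1-carboxylate | COC(=O)[C@]1(C)C=C(I)C(=O)CC1 | intermediate
8 | methyl (1S,4S)-4-hydroxy-3-iodo-1-methylcyclohex-2-ene-1-carboxylate | COC(=O)[C@]1(C)C=C(I)[C@@H](O)CC1 | intermediate
9 | 1-bromobut-2-yne | CC#CCBr | starting material
10 | methyl (1S,4S)-4-(but-2-yn-1-yloxy)-3-iodo-1-methylcyclohex-2-ene-1-carboxylate | COC(=O)[C@]1(C)C=C(I)[C@@H](OCC#CC)CC1 | intermediate
11 | methyl (1S,2S)-2-(1-hydroxybut-2-yn-1-yl)-3-iodo-1-methylcyclohex-3-ene-1-carboxylate (both carbinol epimers) | COC(=O)[C@@]1(C)CCC=C(I)[C@@H]1C(O)C#CC | intermediate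
12 | methyl (1S,2S)-2-(but-2-ynoyl)-3-iodo-1-methylcyclohex-3-ene-1-carboxylate | COC(=O)[C@@]1(C)CCC=C(I)[C@@H]1C(=O)C#CC | intermediate
13 | methyl (1S,2S)-2-[(1S)-1-hydroxybut-2-yn-1-yl]-3-iodo-1-methylcyclohex-3-ene-1-carboxylate | COC(=O)[C@@]1(C)CCC=C(I)[C@@H]1[C@H](O)C#CC | intermediate
14 | methyl 2-bromopropanoate | CC(Br)C(=O)OC | starting material
15 | bromo(1-methoxy-1-oxopropan-2-yl)zinc | COC(=O)C(C)[Zn]Br | intermediate
16 | methyl (1S,2S)-2-[(1S)-1-hydroxybut-2-yn-1-yl]-3-(1-methoxy-1-oxopropan-2-yl)-1-methylcyclohex-3-ene-1-carboxylate (C9 epimers) | COC(=O)C(C)C1=CCC[C@](C)(C(=O)OC)[C@H]1[C@H](O)C#CC | intermediate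
17 | methyl (1S,2S)-2-[(1R,2Z)-1-hydroxybut-2-en-1-yl]-3-(1-methoxy-1-oxopropan-2-yl)-1-methylcyclohex-3-ene-1-carboxylate (C9 epimers) | COC(=O)C(C)C1=CCC[C@](C)(C(=O)OC)[C@H]1[C@H](O)/C=C\C | intermediate
18 | methyl (1R,4R,8S,8aS)-4,8-dimethyl-3-oxo-1-[(Z)-prop-1-en-1-yl]-3,4,6,7,8,8a-hexahydro-1H-isochromene-8-carboxylate (ring A fused δ-lactone; used with its 4S epimer) | C[C@H]1C(=O)O[C@H](/C=C\C)[C@H]2C1=CCC[C@]2(C)C(=O)OC | intermediate
19 | methyl (1R,8S,8aS)-4,8-dimethyl-1-[(Z)-prop-1-en-1-yl]-3-(trimethylsilyloxy)-6,7,8,8a-tetrahydro-1H-isochromene-8-carboxylate | C[Si](C)(C)OC1=C(C)C2=CCC[C@](C)(C(=O)OC)[C@H]2[C@@H](/C=C\C)O1 | intermediate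
20 | trimethylsilyl (1S,2R,4aS,5S)-5-(methoxycarbonyl)-1,2,5-trimethyl-1,2,4a,5,6,7-hexahydronaphthalene-1-carboxylate | C[Si](C)(C)OC(=O)[C@]1(C)C2=CCC[C@](C)(C(=O)OC)[C@H]2C=C[C@H]1C | intermediate
21 | (1S,2R,4aS,5S)-5-(methoxycarbonyl)-1,2,5-trimethyl-1,2,4a,5,6,7-hexahydronaphthalene-1-carboxylic acid | OC(=O)[C@]1(C)C2=CCC[C@](C)(C(=O)OC)[C@H]2C=C[C@H]1C | intermediate
22 | methyl (1S,5S,6R,8aS)-5-(chlorocarbonyl)-1,5,6-trimethyl-1,2,3,5,6,8a-hexahydronaphthalene-1-carboxylate | ClC(=O)[C@]1(C)C2=CCC[C@](C)(C(=O)OC)[C@H]2C=C[C@H]1C | intermediate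
23 | methyl (1S,5S,6R,8aS)-5-formyl-1,5,6-trimethyl-1,2,3,5,6,8a-hexahydronaphthalene-1-carboxylate | O=C[C@]1(C)C2=CCC[C@](C)(C(=O)OC)[C@H]2C=C[C@H]1C | intermediate
24 | dimethyl (2-oxopropyl)phosphonate | COP(=O)(CC(C)=O)OC | starting material
25 | methyl (1S,5S,6R,8aS)-1,5,6-trimethyl-5-[(E)-3-oxobut-1-en-1-yl]-1,2,3,5,6,8a-hexahydronaphthalene-1-carboxylate | CC(=O)/C=C/[C@]1(C)C2=CCC[C@](C)(C(=O)OC)[C@H]2C=C[C@H]1C | intermediate
26 | methyl (1S,5S,6R,8aS)-1,5,6-trimethyl-5-(3-oxobutyl)-1,2,3,5,6,7,8,8a-octahydronaphthalene-1-carboxylate | CC(=O)CC[C@]1(C)C2=CCC[C@](C)(C(=O)OC)[C@H]2CC[C@H]1C | intermediate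
27 | triethyl phosphonoacetate | CCOC(=O)CP(=O)(OCC)OCC | starting material
28 | methyl (1S,5S,6R,8aS)-5-[(E)-5-ethoxy-3-methyl-5-oxopent-3-en-1-yl]-1,5,6-trimethyl-1,2,3,5,6,7,8,8a-octahydronaphthalene-1-carboxylate | CCOC(=O)/C=C(\C)CC[C@]1(C)C2=CCC[C@](C)(C(=O)OC)[C@H]2CC[C@H]1C | intermediate
29 | methyl (1S,5S,6R,8aS)-5-[(E)-5-hydroxy-3-methylpent-3-en-1-yl]-1,5,6-trimethyl-1,2,3,5,6,7,8,8a-octahydronaphthalene-1-carboxylate | OC/C=C(\C)CC[C@]1(C)C2=CCC[C@](C)(C(=O)OC)[C@H]2CC[C@H]1C | intermediate
30 | methyl (1S,5S,6R,8aS)-5-{2-[(2S,3S)-3-(hydroxymethyl)-2-methyloxiran-2-yl]ethyl}-1,5,6-trimethyl-1,2,3,5,6,7,8,8a-octahydronaphthalene-1-carboxylate | OC[C@@H]1O[C@@]1(C)CC[C@]1(C)C2=CCC[C@](C)(C(=O)OC)[C@H]2CC[C@H]1C | intermediate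
31 | methyl (1S,5S,6R,8aS)-1,5,6-trimethyl-5-[(3S,4R)-3,4,5-trihydroxy-3-methylpentyl]-1,2,3,5,6,7,8,8a-octahydronaphthalene-1-carboxylate | OC[C@@H](O)[C@@](C)(O)CC[C@]1(C)C2=CCC[C@](C)(C(=O)OC)[C@H]2CC[C@H]1C | intermediate
32 | (1S,5S,6R,8aS)-1,5,6-trimethyl-5-[(3S,4R)-3,4,5-trihydroxy-3-methylpentyl]-1,2,3,5,6,7,8,8a-octahydronaphthalene-1-carboxylic acid | OC[C@@H](O)[C@@](C)(O)CC[C@]1(C)C2=CCC[C@](C)(C(=O)O)[C@H]2CC[C@H]1C | intermediate
33 | tert-butyldimethylsilyl (1S,5S,6R,8aS)-5-[(3S,4R)-5-(tert-butyldimethylsilyloxy)-3,4-dihydroxy-3-methylpentyl]-1,5,6-trimethyl-1,2,3,5,6,7,8,8a-octahydronaphthalene-1-carboxylate | CC(C)(C)[Si](C)(C)OC[C@@H](O)[C@@](C)(O)CC[C@]1(C)C2=CCC[C@](C)(C(=O)O[Si](C)(C)C(C)(C)C)[C@H]2CC[C@H]1C | intermediate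
34 | tert-butyldimethylsilyl (1S,5S,6R,8aS)-5-[(3S,4R)-4-acetoxy-5-(tert-butyldimethylsilyloxy)-3-hydroxy-3-methylpentyl]-1,5,6-trimethyl-1,2,3,5,6,7,8,8a-octahydronaphthalene-1-carboxylate | CC(C)(C)[Si](C)(C)OC[C@@H](OC(C)=O)[C@@](C)(O)CC[C@]1(C)C2=CCC[C@](C)(C(=O)O[Si](C)(C)C(C)(C)C)[C@H]2CC[C@H]1C | intermediate
35 | (1S,5S,6R,8aS)-5-[(3S,4R)-4-acetoxy-3,5-dihydroxy-3-methylpentyl]-1,5,6-trimethyl-1,2,3,5,6,7,8,8a-octahydronaphthalene-1-carboxylic acid (CNP0164901.1) | CC(=O)O[C@H](CO)[C@@](C)(O)CC[C@]1(C)C2=CCC[C@](C)(C(=O)O)[C@H]2CC[C@H]1C | target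

## Step count and least certain steps

Total step count: 23. Longest linear sequence: 23 steps, from 1 and 2 to 35; 9, 14, 24 and 27 are purchased and enter the one linear sequence.

Step 13 (key step). The process most likely to fail is the rearrangement itself. The lactone ring of 19 is flattened by three trigonal carbons, and in the boat the (Z)-methyl is eclipsed with C10. The silyl ketene acetal may therefore decompose, or be silylated on carbon, before it rearranges. The fallback makes the C8–C9 bond by an intramolecular Tsuji–Trost allylation instead, sets out from 13 and returns at 21.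
- Negishi coupling as in step 10, but with the zinc reagent from tert-butyl 2-bromopropanoate, would give the tert-butyl ester analogue of 16, tert-butyl methyl hydroxy diester F1.
- Semihydrogenation as in step 11 would give the (Z)-allylic alcohol F2.
- Methyl chloroformate and pyridine would give the allylic methyl carbonate F3.
- Pd(PPh3)4 with LiN(SiMe3)2 in THF would ionise the carbonate with inversion. The C9 ester dienolate would attack C8 anti to palladium, that is on the face the oxygen left, as in the sigmatropic shift, closing ring B to the bicyclic tert-butyl methyl diester F4.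
- Me3SiOTf and 2,6-lutidine would remove the tert-butyl group and give 21.
- The weak point is that C8 keeps its configuration only if cyclisation is faster than syn/anti isomerisation of the allyl complex.

Step 10. Oxidative addition at the hindered C10 iodide is followed by coupling with a secondary zinc enolate. Transmetalation or reductive elimination may be too slow, so that protonolysis of the reagent and reduction of the iodide take over. The fallback brings in C9, C11 and C20 as an isopropenyl group, sets out from 13 and returns at 18.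
- Suzuki–Miyaura coupling with isopropenylboronic acid pinacol ester (Pd(PPh3)4, K3PO4, dioxane/H2O) would give the diene alkynol F5.
- 9-Borabicyclo[3.3.1]nonane should add to the 1,1-disubstituted terminus faster than to the internal alkyne, and NaBO3 would give the alkynyl diol F6 (C9 epimers).
- Semihydrogenation as in step 11 would give the (Z)-alkenyl diol F7.
- TEMPO with PhI(OAc)2 would oxidise the primary alcohol and then the lactol, giving 18.

Step 7. Deprotonation of the propargylic ether by an amide base may be incomplete or slow. At the higher temperature then needed, [1,2]-shift and attack at the iodoalkene may compete. The fallback replaces the [2,3] shift by a [3,3] shift with the same 1,3-transfer of chirality, sets out from 8 and returns at 11.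
- Esterification with (4-methoxybenzyloxy)acetic acid (dicyclohexylcarbodiimide, 4-(dimethylamino)pyridine) would give the glycolate ester F8.
- Ireland–Claisen rearrangement (KN(SiMe3)2, Me3SiCl, −78 → 25 °C) would give the α-alkoxy acid F9, with C6 bonded to C5 on the face of the former C1 oxygen.
- 2,3-Dichloro-5,6-dicyano-1,4-benzoquinone would give the α-hydroxy acid F10.
- Pb(OAc)4 would cleave it to the aldehyde F11.
- 1-Propynylmagnesium bromide (CH3C≡CMgBr) at −78 °C would give 11.

Step 9. The catalyst has to override the Felkin–Anh preference of the substrate. Poor facial selectivity in this mismatched case, or epimerisation at C5 of the ynone, would erode the C5/C6 relation on which step 13 depends. The fallback accepts substrate control and inverts afterwards, sets out from 12 and returns at 13.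
- Luche reduction (NaBH4, CeCl3, MeOH, −78 °C) would give mainly the (6R)-alcohol F12.
- A Mitsunobu reaction with 4-nitrobenzoic acid would give the inverted (6S)-4-nitrobenzoate F13.
- K2CO3 in MeOH would release 13.

Step 17. The olefination of a methyl ketone is only moderately (E)-selective, so material is lost as the (Z)-enoate; step 18 also carries a risk of partial reduction of the C18 ester. The fallback builds the trisubstituted olefin by carbometalation, sets out from 26 and returns at 29, so it bypasses 28 and step 18.
- Kinetic enolisation toward the methyl group (LiN(i-Pr)2, −78 °C), trapping with ClP(O)(OEt)2 and elimination with more LiN(i-Pr)2 would give the terminal alkyne F14.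
- Zirconium-catalysed carboalumination (Me3Al, Cp2ZrCl2, CH2Cl2), then n-BuLi and (CH2O)n, would give 29 with the (E)-geometry fixed by syn addition.

Step 20. The epoxide should open readily, but acyl substitution at the tertiary C18 ester may stall, and forcing it may start to move the C1=C10 olefin. The fallback cleaves the ester at the methyl carbon instead and makes no new compound (F0).
- The opening is run under milder base (NaOH, t-BuOH/H2O, 80 °C) and 31 is isolated.
- LiSPr in hexamethylphosphoramide then attacks the O-methyl group (SN2) and gives 32.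

## Further compounds

F1 | step 13 | tert-butyl ester analogue of 16: methyl (1S,2S)-3-(1-tert-butoxy-1-oxopropan-2-yl)-2-[(1S)-1-hydroxybut-2-yn-1-yl]-1-methylcyclohex-3-ene-1-carboxylate (C9 epimers) | CC(C)(C)OC(=O)C(C)C1=CCC[C@](C)(C(=O)OC)[C@H]1[C@H](O)C#CC
F2 | step 13 | methyl (1S,2S)-3-(1-tert-butoxy-1-oxopropan-2-yl)-2-[(1R,2Z)-1-hydroxybut-2-en-1-yl]-1-methylcyclohex-3-ene-1-carboxylate (C9 epimers) | CC(C)(C)OC(=O)C(C)C1=CCC[C@](C)(C(=O)OC)[C@H]1[C@H](O)/C=C\C
F3 | step 13 | allylic methyl carbonate of F2 | CC(C)(C)OC(=O)C(C)C1=CCC[C@](C)(C(=O)OC)[C@H]1[C@H](OC(=O)OC)/C=C\C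
F4 | step 13 | 1-tert-butyl 5-methyl (1S,2R,4aS,5S)-1,2,5-trimethyl-1,2,4a,5,6,7-hexahydronaphthalene-1,5-dicarboxylate | CC(C)(C)OC(=O)[C@]1(C)C2=CCC[C@](C)(C(=O)OC)[C@H]2C=C[C@H]1C
F5 | step 10 | methyl (1S,2S)-2-[(1S)-1-hydroxybut-2-yn-1-yl]-1-methyl-3-(prop-1-en-2-yl)cyclohex-3-ene-1-carboxylate | COC(=O)[C@@]1(C)CCC=C(C(C)=C)[C@@H]1[C@H](O)C#CC
F6 | step 10 | methyl (1S,2S)-2-[(1S)-1-hydroxybut-2-yn-1-yl]-3-(1-hydroxypropan-2-yl)-1-methylcyclohex-3-ene-1-carboxylate (C9 epimers) | COC(=O)[C@@]1(C)CCC=C(C(C)CO)[C@@H]1[C@H](O)C#CC
F7 | step 10 | methyl (1S,2S)-2-[(1R,2Z)-1-hydroxybut-2-en-1-yl]-3-(1-hydroxypropan-2-yl)-1-methylcyclohex-3-ene-1-carboxylate (C9 epimers) | COC(=O)[C@@]1(C)CCC=C(C(C)CO)[C@@H]1[C@H](O)/C=C\C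
F8 | step 7 | methyl (1S,4S)-3-iodo-4-{[(4-methoxybenzyloxy)acetyl]oxy}-1-methylcyclohex-2-ene-1-carboxylate | COC(=O)[C@]1(C)C=C(I)[C@@H](OC(=O)COCc2ccc(OC)cc2)CC1
F9 | step 7 | 2-[(1S,6S)-2-iodo-6-(methoxycarbonyl)-6-methylcyclohex-2-en-1-yl]-2-(4-methoxybenzyloxy)acetic acid (C6 epimers) | COC(=O)[C@@]1(C)CCC=C(I)[C@@H]1C(OCc2ccc(OC)cc2)C(=O)O
F10 | step 7 | 2-hydroxy-2-[(1S,6S)-2-iodo-6-(methoxycarbonyl)-6-methylcyclohex-2-en-1-yl]acetic acid (C6 epimers) | COC(=O)[C@@]1(C)CCC=C(I)[C@@H]1C(O)C(=O)O
F11 | step 7 | methyl (1S,2S)-2-formyl-3-iodo-1-methylcyclohex-3-ene-1-carboxylate | COC(=O)[C@@]1(C)CCC=C(I)[C@@H]1C=O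
F12 | step 9 | methyl (1S,2S)-2-[(1R)-1-hydroxybut-2-yn-1-yl]-3-iodo-1-methylcyclohex-3-ene-1-carboxylate | COC(=O)[C@@]1(C)CCC=C(I)[C@@H]1[C@@H](O)C#CC
F13 | step 9 | (1S)-1-[(1S,6S)-2-iodo-6-(methoxycarbonyl)-6-methylcyclohex-2-en-1-yl]but-2-yn-1-yl 4-nitrobenzoate | COC(=O)[C@@]1(C)CCC=C(I)[C@@H]1[C@H](OC(=O)c2ccc(cc2)[N+](=O)[O-])C#CC
F14 | step 17 | methyl (1S,5S,6R,8aS)-5-(but-3-yn-1-yl)-1,5,6-trimethyl-1,2,3,5,6,7,8,8a-octahydronaphthalene-1-carboxylate | C#CCC[C@]1(C)C2=CCC[C@](C)(C(=O)OC)[C@H]2CC[C@H]1C
F0 | step 20 | none | none
A1 | alternative 1 | 3-hydroxy-18-(tert-butyldiphenylsilyloxy)halim-1(10)-ene with a phenylsulfonyl group on C12 | O=S(=O)(c1ccccc1)CC[C@]2(C)C3=CC[C@@H](O)[C@](C)(CO[Si](c4ccccc4)(c5ccccc5)C(C)(C)C)[C@H]3CC[C@H]2C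
A2 | alternative 2 | halim-1(10)-ene core with C18 as a 2-methoxy-1,3-dithiane and the C13 ketone as a dioxolane | CC3(OCCO3)CC[C@]1(C)C2=CCC[C@](C)(C4(OC)SCCCS4)[C@H]2CC[C@H]1C
A3 | alternative 3 | tricyclic Diels–Alder lactone (C19 carbonyl to C6 oxygen) with the C18 methyl ester and the C13 ketone as a dioxolane | CC5(OCCO5)CC[C@]1(C)C2=CCC[C@]3(C(=O)OC)[C@H]2[C@@H](OC3=O)C[C@H]1C
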